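The ratio of J formed to X lost in the south-east flask at 40.0 h was 1.72, so Q was feeding X, and I followed X and Q together as one pool.

- south-east: X 20 mM; Q 20 mM; L 1.9 mM (held); the very flask that is asked about, followed so far
- flask: X 20 mM; L 1.9 mM (held); Q 20 mM; time 10 d

south-east run (percent of the X and Q together charged)

| time / h | J / % | D / % | X / % |
|---|---|---|---|
| 3.00 | 4.8 | 0 | 45.6 |
| 8.00 | 11.5 | 1.1 | 41.0 |
| 20.0 | 27.0 | 0.5 | 32.6 |
| 40.0 | 45.0 | 0 | 23.9 |

(standard deviation of a reading: 0.5 percentage points)

- Z is single-handed; X and Q are mirror images of each other, charged as a racemate, each of them at the stated concentration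
- at the start none of L is in solution
- an excess is the difference of the two amounts in percent of their sum
- an excess is below zero if the other one leads
- the handed part of Z does not stay in what it makes, so the products of the two hands are mirror images too

- J and D together, in percent of the X and Q charged together, at 10 d
- excess of J over D in the product at 10 d
- whether the exchange between X and Q keeps pace with the reaction: how far the product's excess at 10 d gets from its value without exchange to its value with instant exchange (above 80% keeps pace, below 20% hardly takes part, else lags behind)

The south-east flask still held 55.0% of the pool at 40.0 h. Read as a steady first-order fall (pseudo-first-order), this gives the pool half-life, the time in which X and Q together halve, as 1.93 d. Over 10 d that leaves 2.77% of the pool, so I expected y of 97.2%.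

The forecast gave y 97% (95.5% to 98.2%), eP 97.8% (95% to 99.7%) and "keeps pace", noting “The fraction reached is about 95%”. My reckoning and its figure for y differed by 0.23 percentage points.

The flask gave y 97.4%, eP 97.8% and "keeps pace", at 96% of the way.

    Z → G (k = 0.0650 h⁻¹)
    L ⇌ Z, rate k2*(csat - [Z]) (kL = 14.0 h⁻¹)
    Z + Q → D (k = 0.160 M⁻¹ h⁻¹)
    Z + X → J (k = 18.0 M⁻¹ h⁻¹)
    X ⇌ Q (k = 0.0700 h⁻¹)

In the flask the turning of X into Q had a half-life of 0.41 d, counted by its forward rate alone, which is 4.71 times shorter than the pool half-life of 1.93 d, and among what was left of the two Q led X by an excess of 11.3% at 1.00 d. The pool half-life put 16.6% of the pool in the flask at 5.00 d, where X stood at 7.17% and Q at 9.10%, together 16.3%.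

The numbers in the tables stem from a simulated flask with constants of no real substance; the scatter is artificial.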